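**Plan**
- Feature: ring B is a 1,4-phenylene whose C1 carries only the ether oxygen to ring A and whose C4 carries only the benzylic CH2 of the bridge to ring C. An oxygen and a carbon para on one ring is the pattern a 2-aryloxybuta-1,3-diene and a terminal alkynyl ketone give in a [4+2] addition.
- Cuts, in retrosynthetic order: the two phenol O–H (as O–Me), the bridge CH2 on ring B (as C=O), two ring-B hydrogens (as the 1,4-cyclohexadiene), then the ring-B bonds C3–C4 and C5–C6, which opens ring B and the 18-membered ring together.
- Further cuts: the dienyl C=CH2 (ester methylenation), the phenol–acryloyl bond, C(OH)–C≡CH, the ring D–O–ring C ether (Ullmann) and the ring A–CH2CH2–ring D bridge (Wittig, then reduction).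
- Forward: rings A, D and C are bought. The A–D bridge, the D–O–C ether, the side chain and the dienyl ether follow. Ring B and the macrocycle arise in one cycloaddition, and aromatisation, deoxygenation and demethylation finish.
- Stereochemistry: the target has no stereocentre; the carbinol centres of 18 and 22 are racemic and are erased in the following transformation.

Key step: step 13

Assumption: marchantin C has no stereocentre and no configurationally stable axis or plane at room temperature, so the "single enantiomer" is the achiral compound and nothing has to be controlled.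

**Route**

Step 1
Reactants: 1 3-(benzyloxy)-4-methoxybenzaldehyde; 2 (3-bromobenzyl)triphenylphosphonium bromide
Product: 4 2-(benzyloxy)-4-[2-(3-bromophenyl)ethenyl]-1-methoxybenzene (E/Z mixture), via phosphorus ylide 3 (not isolated)
Conditions: KOtBu, THF, 0 °C to rt
Reagents that add atoms: none
Why: Wittig olefination of an aromatic aldehyde with a semi-stabilised benzylic ylide is reliable, and the alkene geometry is irrelevant because the double bond is saturated in step 2.

Step 2
Reactants: 4 2-(benzyloxy)-4-[2-(3-bromophenyl)ethenyl]-1-methoxybenzene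
Product: 5 2-(benzyloxy)-4-[2-(3-bromophenyl)ethyl]-1-methoxybenzene
Conditions: TsNHNH2, NaOAc, DME/H2O, reflux
Reagents that add atoms: none
Why: Diimide reduction delivers H2 to the stilbene C=C by concerted syn transfer and leaves the aryl bromide and the benzyl ether, which palladium-catalysed hydrogenation would cleave.

Step 3
Reactants: 5 2-(benzyloxy)-4-[2-(3-bromophenyl)ethyl]-1-methoxybenzene; 6 o-eugenol (2-allyl-6-methoxyphenol)
Product: 7 1-allyl-2-{3-[2-(3-benzyloxy-4-methoxyphenyl)ethyl]phenoxy}-3-methoxybenzene
Conditions: CuI (10 mol %), picolinic acid (20 mol %), K3PO4, DMSO, 90 °C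
Reagents that add atoms: none
Why: Ullmann-type copper-catalysed diaryl ether coupling with picolinic acid as ligand tolerates di-ortho-substituted phenols and unactivated aryl bromides, and the phosphate base is too weak to move the allyl double bond into conjugation.

Step 4
Reactants: 7 1-allyl-2-{3-[2-(3-benzyloxy-4-methoxyphenyl)ethyl]phenoxy}-3-methoxybenzene
Product: 9 2-{2-[3-(2-(3-benzyloxy-4-methoxyphenyl)ethyl)phenoxy]-3-methoxyphenyl}ethanol, via arylacetaldehyde 8 (not isolated)
Conditions: O3, CH2Cl2/MeOH, Sudan III, −78 °C; then NaBH4, −78 °C to rt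
Reagents that add atoms: ozone, [O-][O+]=O
Why: Ozonolysis with reductive borohydride work-up cleaves the only C=C bond and reduces the enolisable arylacetaldehyde in the same flask, the indicator dye guarding the electron-rich arenes against excess ozone.

Step 5
Reactants: 9 2-{2-[3-(2-(3-benzyloxy-4-methoxyphenyl)ethyl)phenoxy]-3-methoxyphenyl}ethanol
Product: 10 tert-butyldimethylsilyl ether of alcohol 9
Conditions: TBSCl, imidazole, DMF, rt
Reagents that add atoms: tert-butyldimethylsilyl chloride, CC(C)(C)[Si](C)(C)Cl
Why: Silylation of a primary alcohol with a silyl chloride and imidazole is routine and masks the hydroxyl group for the acylation and titanium steps.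

Step 6
Reactants: 10 tert-butyldimethylsilyl ether of alcohol 9
Product: 11 5-{2-[3-(2-(2-(tert-butyldimethylsilyloxy)ethyl)-6-methoxyphenoxy)phenyl]ethyl}-2-methoxyphenol
Conditions: H2 (1 atm), 10% Pd/C, EtOAc, rt
Reagents that add atoms: none
Why: Catalytic hydrogenolysis removes the benzyl aryl ether, while the silyl ether, the methyl ethers and the diaryl ether are stable in a non-protic solvent.

Step 7
Reactants: 11 5-{2-[3-(2-(2-(tert-butyldimethylsilyloxy)ethyl)-6-methoxyphenoxy)phenyl]ethyl}-2-methoxyphenol; 12 acryloyl chloride
Product: 13 aryl acrylate (prop-2-enoate ester of phenol 11)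
Conditions: Et3N, CH2Cl2, BHT (trace), −20 to 0 °C
Reagents that add atoms: none
Why: O-acylation of a phenol with an acid chloride and an amine base is fast at low temperature, where the acrylate does not polymerise.

Step 8
Reactants: 13 aryl acrylate (prop-2-enoate ester of phenol 11)
Product: 14 buta-1,3-dien-2-yl aryl ether bearing the silyl-protected side chain
Conditions: Cp2TiMe2 (3 equiv), toluene/THF, 65 °C, dark; filtration through basic alumina
Reagents that add atoms: dimethyltitanocene, C[Ti](C)(C1C=CC=C1)C1C=CC=C1
Why: Petasis methylenation (titanocene methylidene, [2+2] addition to the ester C=O, cycloreversion) converts aryl and α,β-unsaturated esters into enol ethers without acid, and silyl ether, ethers and arenes are inert to the reagent.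

Step 9
Reactants: 14 buta-1,3-dien-2-yl aryl ether bearing the silyl-protected side chain
Product: 15 2-{2-[3-(2-(3-(buta-1,3-dien-2-yloxy)-4-methoxyphenyl)ethyl)phenoxy]-3-methoxyphenyl}ethanol
Conditions: TBAF, THF, 0 °C
Reagents that add atoms: none
Why: Fluoride-mediated desilylation is basic and therefore spares the acid-labile dienyl aryl ether.

Step 10
Reactants: 15 2-{2-[3-(2-(3-(buta-1,3-dien-2-yloxy)-4-methoxyphenyl)ethyl)phenoxy]-3-methoxyphenyl}ethanol
Product: 16 {2-[3-(2-(3-(buta-1,3-dien-2-yloxy)-4-methoxyphenyl)ethyl)phenoxy]-3-methoxyphenyl}acetaldehyde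
Conditions: Dess–Martin periodinane, NaHCO3, CH2Cl2, 0 °C
Reagents that add atoms: none
Why: Bicarbonate-buffered Dess–Martin oxidation takes the primary alcohol to the aldehyde without over-oxidation and without free acid that would hydrolyse the enol ether.

Step 11
Reactants: 16 {2-[3-(2-(3-(buta-1,3-dien-2-yloxy)-4-methoxyphenyl)ethyl)phenoxy]-3-methoxyphenyl}acetaldehyde; 17 ethynylmagnesium bromide
Product: 18 racemic 1-{2-[3-(2-(3-(buta-1,3-dien-2-yloxy)-4-methoxyphenyl)ethyl)phenoxy]-3-methoxyphenyl}but-3-yn-2-ol
Conditions: THF, −78 to 0 °C; aq NH4Cl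
Reagents that add atoms: none
Why: Grignard 1,2-addition of the weakly basic ethynyl nucleophile outruns enolisation of the aldehyde at low temperature, and the new carbinol centre is formed racemic because it is oxidised away in step 12.

Step 12
Reactants: 18 racemic 1-{2-[3-(2-(3-(buta-1,3-dien-2-yloxy)-4-methoxyphenyl)ethyl)phenoxy]-3-methoxyphenyl}but-3-yn-2-ol
Product: 19 1-{2-[3-(2-(3-(buta-1,3-dien-2-yloxy)-4-methoxyphenyl)ethyl)phenoxy]-3-methoxyphenyl}but-3-yn-2-one
Conditions: Dess–Martin periodinane, NaHCO3, CH2Cl2, 0 °C; used at once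
Reagents that add atoms: none
Why: Buffered Dess–Martin oxidation of a secondary propargylic alcohol is the standard entry to a terminal ynone and removes the only stereocentre.

Step 13
Reactants: 19 1-{2-[3-(2-(3-(buta-1,3-dien-2-yloxy)-4-methoxyphenyl)ethyl)phenoxy]-3-methoxyphenyl}but-3-yn-2-one
Product: 20 macrocyclic 1-aryloxy-4-acylcyclohexa-1,4-diene (ring B as the cycloadduct, C=O on the bridge to ring C)
Conditions: PhMe (1 mM, slow addition of 19), BHT (cat.), 120 °C, sealed vessel, dark
Reagents that add atoms: none
Why: This is a thermal intramolecular Diels–Alder reaction in which the HOMO of the 2-aryloxydiene (largest coefficient at C1, the CH2 next to the oxygen-bearing carbon) and the LUMO of the ynone (largest at the terminal CH) combine in a concerted, asynchronous [4+2] addition that joins C1 to the alkyne CH and C4 to the acyl-bearing alkyne carbon. The closest known reaction type is the macrocyclising Diels–Alder reaction of a diene or 2-pyrone with a tethered alkyne, followed by aromatisation to an arene inside a cyclophane. The six-membered ring closes as the cycloadduct itself, and the 18-membered ring closes in the same event because the 14-atom tether from the ring-A oxygen through rings A, D and C to the carbonyl carbon spans the 1,4-positions of the new ring, which is easy while ring B is still a flexible, non-aromatic cyclohexadiene. No stereocentre is formed, since the new ring holds only sp2 carbons and CH2 groups. The step needs para rather than meta regiochemistry, secured by the matched polarity of the oxygenated diene and the ynone because the long tether imposes no orientation of its own, and ring closure rather than intermolecular addition, secured by high dilution, slow addition and a radical inhibitor.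

Step 14
Reactants: 20 macrocyclic 1-aryloxy-4-acylcyclohexa-1,4-diene
Product: 21 macrocyclic aryl ketone (marchantin C dimethyl ether with C=O at the bridge carbon on ring B)
Conditions: DDQ (1.05 equiv), benzene, rt
Reagents that add atoms: none
Why: DDQ dehydrogenation of a 1,4-cyclohexadiene (hydride abstraction from a doubly allylic CH2, then proton loss) is driven by aromatisation and is far faster than oxidation of the benzylic positions.

Step 15
Reactants: 21 macrocyclic aryl ketone
Product: 23 marchantin C dimethyl ether, via benzylic carbinol 22 (not isolated)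
Conditions: Et3SiH (excess), TFA, CH2Cl2, rt to 40 °C
Reagents that add atoms: none
Why: Ionic hydrogenation reduces diaryl-ethanones to bibenzyls by hydride transfer to the protonated ketone, ionisation of the carbinol to a cation stabilised by the para aryloxy group and a second hydride transfer, and it leaves all ethers intact.

Step 16
Reactants: 23 marchantin C dimethyl ether
Product: 24 marchantin C
Conditions: BBr3, CH2Cl2, −78 °C to rt; then H2O
Reagents that add atoms: none
Why: Boron tribromide demethylation cleaves aryl methyl ethers by Lewis acid complexation and bromide attack at methyl, while diaryl ether C–O bonds are inert.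

**Compound list**
1 | 3-(benzyloxy)-4-methoxybenzaldehyde (O-benzylisovanillin) | COc1ccc(C=O)cc1OCc1ccccc1 | starting material
2 | (3-bromobenzyl)triphenylphosphonium bromide | [Br-].Brc1cccc(C[P+](c2ccccc2)(c2ccccc2)c2ccccc2)c1 | starting material
3 | (3-bromobenzylidene)triphenylphosphorane | Brc1cccc(C=P(c2ccccc2)(c2ccccc2)c2ccccc2)c1 | intermediate (not isolated)
4 | 2-(benzyloxy)-4-[2-(3-bromophenyl)ethenyl]-1-methoxybenzene, E/Z mixture | COc1ccc(C=Cc2cccc(Br)c2)cc1OCc1ccccc1 | intermediate
5 | 2-(benzyloxy)-4-[2-(3-bromophenyl)ethyl]-1-methoxybenzene | COc1ccc(CCc2cccc(Br)c2)cc1OCc1ccccc1 | intermediate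
6 | o-eugenol (2-allyl-6-methoxyphenol) | COc1cccc(CC=C)c1O | starting material
7 | 1-allyl-2-{3-[2-(3-benzyloxy-4-methoxyphenyl)ethyl]phenoxy}-3-methoxybenzene | COc1ccc(CCc2cccc(Oc3c(CC=C)cccc3OC)c2)cc1OCc1ccccc1 | intermediate
8 | {2-[3-(2-(3-benzyloxy-4-methoxyphenyl)ethyl)phenoxy]-3-methoxyphenyl}acetaldehyde | COc1ccc(CCc2cccc(Oc3c(CC=O)cccc3OC)c2)cc1OCc1ccccc1 | intermediate (not isolated)
9 | 2-{2-[3-(2-(3-benzyloxy-4-methoxyphenyl)ethyl)phenoxy]-3-methoxyphenyl}ethanol | COc1ccc(CCc2cccc(Oc3c(CCO)cccc3OC)c2)cc1OCc1ccccc1 | intermediate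
10 | tert-butyldimethylsilyl ether of 9 | COc1ccc(CCc2cccc(Oc3c(CCO[Si](C)(C)C(C)(C)C)cccc3OC)c2)cc1OCc1ccccc1 | intermediate
11 | 5-{2-[3-(2-(2-(tert-butyldimethylsilyloxy)ethyl)-6-methoxyphenoxy)phenyl]ethyl}-2-methoxyphenol | COc1ccc(CCc2cccc(Oc3c(CCO[Si](C)(C)C(C)(C)C)cccc3OC)c2)cc1O | intermediate
12 | acryloyl chloride | C=CC(=O)Cl | starting material
13 | aryl acrylate of phenol 11 | COc1ccc(CCc2cccc(Oc3c(CCO[Si](C)(C)C(C)(C)C)cccc3OC)c2)cc1OC(=O)C=C | intermediate
14 | buta-1,3-dien-2-yl ether of phenol 11 (side chain still silylated) | COc1ccc(CCc2cccc(Oc3c(CCO[Si](C)(C)C(C)(C)C)cccc3OC)c2)cc1OC(=C)C=C | intermediate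
15 | 2-{2-[3-(2-(3-(buta-1,3-dien-2-yloxy)-4-methoxyphenyl)ethyl)phenoxy]-3-methoxyphenyl}ethanol | COc1ccc(CCc2cccc(Oc3c(CCO)cccc3OC)c2)cc1OC(=C)C=C | intermediate
16 | {2-[3-(2-(3-(buta-1,3-dien-2-yloxy)-4-methoxyphenyl)ethyl)phenoxy]-3-methoxyphenyl}acetaldehyde | COc1ccc(CCc2cccc(Oc3c(CC=O)cccc3OC)c2)cc1OC(=C)C=C | intermediate
17 | ethynylmagnesium bromide | C#C[Mg]Br | starting material
18 | 1-aryl-but-3-yn-2-ol carrying the dienyl ether, racemic | COc1ccc(CCc2cccc(Oc3c(CC(O)C#C)cccc3OC)c2)cc1OC(=C)C=C | intermediate
19 | 1-aryl-but-3-yn-2-one carrying the dienyl ether (cycloaddition precursor) | COc1ccc(CCc2cccc(Oc3c(CC(=O)C#C)cccc3OC)c2)cc1OC(=C)C=C | intermediate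
20 | macrocyclic 1-aryloxy-4-acylcyclohexa-1,4-diene | COc1ccc2cc1OC1=CCC(=CC1)C(=O)Cc1cccc(OC)c1Oc1cccc(c1)CC2 | intermediate
21 | macrocyclic aryl ketone (bridge C=O on ring B) | COc1ccc2cc1Oc1ccc(cc1)C(=O)Cc1cccc(OC)c1Oc1cccc(c1)CC2 | intermediate
22 | macrocyclic benzylic carbinol, racemic | COc1ccc2cc1Oc1ccc(cc1)C(O)Cc1cccc(OC)c1Oc1cccc(c1)CC2 | intermediate (not isolated)
23 | marchantin C dimethyl ether | COc1ccc2cc1Oc1ccc(cc1)CCc1cccc(OC)c1Oc1cccc(c1)CC2 | intermediate
24 | marchantin C | Oc1ccc2cc1Oc1ccc(cc1)CCc1cccc(O)c1Oc1cccc(c1)CC2 | target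

**Count**
Total steps: 16. Longest linear sequence: 16 (1 to 24; 2, 6, 12 and 17 enter in steps 1, 3, 7 and 11).

**Steps most likely to fail**

Step 13. The slow ring closure may lose to oligomerisation, or the ynone and the diene may decay thermally before they meet. The fallback gives up the cycloaddition, takes ring B as a ready arene and closes the macrocycle at the ring A–O–ring B ether. It sets out from alcohol 9, which is oxidised (Dess–Martin periodinane, NaHCO3) to aldehyde 8. Addition of 4-fluorophenylmagnesium bromide should give the racemic 1-(4-fluorophenyl)-2-arylethanol F1, and a second buffered Dess–Martin oxidation the benzyl-protected 4-fluorophenyl ketone F2. Hydrogenolysis (H2, Pd/C, EtOAc) frees the ring-A phenol to give the fluoro ketone phenol F3. Cs2CO3 in DMF at high dilution and about 100 °C should then close the 18-membered ring by intramolecular nucleophilic aromatic substitution of the phenoxide on the fluoride para to the ketone. This comes back to the route at aryl ketone 21, from which steps 15 and 16 follow.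

Step 8. The acrylate may polymerise or take up the reagent in a conjugate sense, and the dienyl ether may hydrolyse during isolation. The fallback makes the diene by elimination, without titanium. It sets out from phenol 11. Palladium(0)-catalysed opening of 2-vinyloxirane (Pd2(dba)3, racemic trans-1,2-diaminocyclohexane bis(2-diphenylphosphinobenzamide) ligand, CH2Cl2, rt) should give the branched, racemic 2-aryloxybut-3-en-1-ol F4. Appel iodination (I2, PPh3, imidazole) gives the primary iodide F5, and KOtBu in THF at 0 °C removes HI across the oxygen-bearing carbon in an E2 elimination. This comes back to the route at dienyl ether 14.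

Step 12. Acetic acid released by the oxidant may hydrolyse the dienyl ether, and the free terminal ynone may decompose during oxidation and purification. The fallback carries the alkyne silylated through the oxidation and unmasks the ynone last, under nearly neutral conditions. It sets out from aldehyde 16. Lithium (trimethylsilyl)acetylide in THF at −78 °C should give the racemic silylated alkynol F6, and buffered Dess–Martin oxidation the more robust trimethylsilyl ynone F7, which can be purified. Aqueous borax in MeOH/THF at rt then removes the silyl group. This comes back to the route at ynone 19, used directly in step 13.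

**Further compounds**
F1 | step 13 | racemic 1-(4-fluorophenyl)-2-{2-[3-(2-(3-benzyloxy-4-methoxyphenyl)ethyl)phenoxy]-3-methoxyphenyl}ethanol | COc1ccc(CCc2cccc(Oc3c(CC(O)c4ccc(F)cc4)cccc3OC)c2)cc1OCc1ccccc1
F2 | step 13 | 1-(4-fluorophenyl)-2-{2-[3-(2-(3-benzyloxy-4-methoxyphenyl)ethyl)phenoxy]-3-methoxyphenyl}ethanone | COc1ccc(CCc2cccc(Oc3c(CC(=O)c4ccc(F)cc4)cccc3OC)c2)cc1OCc1ccccc1
F3 | step 13 | 1-(4-fluorophenyl)-2-{2-[3-(2-(3-hydroxy-4-methoxyphenyl)ethyl)phenoxy]-3-methoxyphenyl}ethanone | COc1ccc(CCc2cccc(Oc3c(CC(=O)c4ccc(F)cc4)cccc3OC)c2)cc1O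
F4 | step 8 | racemic 2-aryloxybut-3-en-1-ol from phenol 11 | COc1ccc(CCc2cccc(Oc3c(CCO[Si](C)(C)C(C)(C)C)cccc3OC)c2)cc1OC(CO)C=C
F5 | step 8 | racemic 1-iodo-2-aryloxybut-3-ene from F4 | COc1ccc(CCc2cccc(Oc3c(CCO[Si](C)(C)C(C)(C)C)cccc3OC)c2)cc1OC(CI)C=C
F6 | step 12 | racemic 1-aryl-4-(trimethylsilyl)but-3-yn-2-ol carrying the dienyl ether | COc1ccc(CCc2cccc(Oc3c(CC(O)C#C[Si](C)(C)C)cccc3OC)c2)cc1OC(=C)C=C
F7 | step 12 | 1-aryl-4-(trimethylsilyl)but-3-yn-2-one carrying the dienyl ether | COc1ccc(CCc2cccc(Oc3c(CC(=O)C#C[Si](C)(C)C)cccc3OC)c2)cc1OC(=C)C=C
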